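The chain is numbered C1 (benzylic CH2) to C8 (CH3). The target is the (3S,5R), that is 1,3-syn, diacetate of 1-(4-hydroxy-3-methoxyphenyl)octane-3,5-diol.
Retrosynthetic cuts, in order: the two O–acetyl bonds and a benzyl cap on the phenol; C6–C7 (ethyl nucleophile on a C5–C6 epoxide); C5–O5 (key cut, back to a C5=C6 alkene); C3–C4 (allyl onto the C1–C3 arylpropanal).
Enabling feature: O5 is 1,3-syn to O3, and C5–C6 can be the terminal alkene of a homoallylic alcohol. A tert-butyl carbonate on O3 can therefore reach C5 through its carbonyl oxygen and close the six-membered ring C3–O3–C(=O)–O5–C5–C4, a 1,3-dioxan-2-one.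
Forward order: aryl-C1–C3 aldehyde, C4–C6 by allylation, the temporary dioxanone ring, a transient oxirane, C7–C8 by epoxide opening, then acetylation and debenzylation.
Stereochemistry: C3 comes from a reagent-controlled Brown allylation and C5 from C3 by 1,3-induction in the chair-like cyclisation. No C–O bond at C3 or C5 is broken afterwards.

Key step: step 5

Step 1
Reactants: 1 dihydroconiferyl alcohol; 2 benzyl bromide
Product: 3 3-[4-(benzyloxy)-3-methoxyphenyl]propan-1-ol
Conditions: BnBr, K2CO3, acetone, reflux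
Reagents that add atoms: benzyl bromide 2, BrCc1ccccc1
Why: In this Williamson ether synthesis K2CO3 deprotonates only the far more acidic phenol, so the phenoxide alone should be benzylated and the primary alcohol stays free.

Step 2
Reactants: 3 3-[4-(benzyloxy)-3-methoxyphenyl]propan-1-ol
Product: 4 3-[4-(benzyloxy)-3-methoxyphenyl]propanal
Conditions: TEMPO (cat.), PhI(OAc)2, CH2Cl2, rt
Reagents that add atoms: none
Why: The TEMPO-catalysed oxoammonium oxidation with PhI(OAc)2 as terminal oxidant should stop at the aldehyde and leaves aryl and benzyl ethers alone.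

Step 3
Reactants: 4 3-[4-(benzyloxy)-3-methoxyphenyl]propanal; 5 (+)-B-allyldiisopinocampheylborane (commercial salt-free 1 M solution in pentane, the reagent derived from (−)-α-pinene)
Product: 7 (3S)-1-[4-(benzyloxy)-3-methoxyphenyl]hex-5-en-3-ol, via borinate ester 6 (not isolated)
Conditions: 5, Et2O, −78 °C; then 3 M NaOH, 30% H2O2, 0 °C to rt
Reagents that add atoms: (+)-B-allyldiisopinocampheylborane 5, C=CCB([C@H]1C[C@H]2C[C@@H]([C@@H]1C)C2(C)C)[C@H]1C[C@H]2C[C@@H]([C@@H]1C)C2(C)C
Why: In the Brown allylation the allyl group travels through a closed Zimmerman–Traxler chair in which these isopinocampheyl groups leave the re face of the aldehyde open, which should set C3 as (S) and form C3–C4, and alkaline peroxide then releases the alcohol from boron.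

Step 4
Reactants: 7 (3S)-1-[4-(benzyloxy)-3-methoxyphenyl]hex-5-en-3-ol; 8 di-tert-butyl dicarbonate
Product: 9 tert-butyl (3S)-1-[4-(benzyloxy)-3-methoxyphenyl]hex-5-en-3-yl carbonate
Conditions: Boc2O, DMAP (cat.), MeCN, rt
Reagents that add atoms: di-tert-butyl dicarbonate 8, CC(C)(C)OC(=O)OC(=O)OC(C)(C)C
Why: DMAP-catalysed acyl transfer from Boc2O to the secondary alcohol takes place at oxygen only, so the mixed carbonate should form with C3 unchanged.

Step 5
Reactants: 9 tert-butyl (3S)-1-[4-(benzyloxy)-3-methoxyphenyl]hex-5-en-3-yl carbonate; 10 iodine monobromide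
Product: 12 (4S,6S)-4-{2-[4-(benzyloxy)-3-methoxyphenyl]ethyl}-6-(iodomethyl)-1,3-dioxan-2-one, via tert-butoxydioxanylium bromide 11 (not isolated)
Conditions: IBr (1.05 equiv, 1 M in CH2Cl2, slow addition), PhMe, −85 °C
Reagents that add atoms: iodine monobromide 10, IBr
Why: Iodine monobromide activates the C5=C6 π bond as an iodonium ion in a reversible step, the Lewis-basic carbonyl oxygen of the O3 carbonate attacks C5 anti to iodine to make the C5–O5 and C6–iodine bonds, and cation 11 then loses its tert-butyl group as isobutene, which makes the closure irreversible. The closest known reaction type is the iodocarbonate cyclisation of homoallylic tert-butyl carbonates, a halocyclisation akin to iodolactonisation that is routinely run on terminal alkenes two carbons away from a secondary carbinol. The 1,3-dioxan-2-one closes in the 6-exo mode, because the iodonium ion carries more positive charge at the substituted carbon C5 and the 7-endo attack at C6 would need a larger and looser transition state. C5 is set by C3: of the two chair-like arrangements of the closing ring, the one that keeps both the C1–C2 arylethyl chain and the C6 iodonium carbon equatorial is lower in energy, and it leads to the cis-(4S,6S) ring, that is to O3 and O5 syn. The step needs the alkene to react ahead of the electron-rich dialkoxyarene, which should be secured by the internal nucleophile poised for a six-membered closure, the capped phenol, barely more than one equivalent of IBr added slowly, and the very low temperature in a non-polar solvent.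

Step 6
Reactants: 12 (4S,6S)-4-{2-[4-(benzyloxy)-3-methoxyphenyl]ethyl}-6-(iodomethyl)-1,3-dioxan-2-one
Product: 14 (2S)-4-[4-(benzyloxy)-3-methoxyphenyl]-1-[(2S)-oxiran-2-yl]butan-2-ol, via iodo diol 13 (not isolated)
Conditions: K2CO3 (3 equiv), MeOH, 0 °C to rt
Reagents that add atoms: none
Why: Methanolysis of the cyclic carbonate (transesterification) frees O5, which displaces the neighbouring iodide in an intramolecular Williamson 3-exo-tet closure, and since neither C3–O nor C5–O is broken both centres keep their configuration.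

Step 7
Reactants: 14 (2S)-4-[4-(benzyloxy)-3-methoxyphenyl]-1-[(2S)-oxiran-2-yl]butan-2-ol; 15 ethylmagnesium bromide
Product: 16 (3S,5R)-1-[4-(benzyloxy)-3-methoxyphenyl]octane-3,5-diol
Conditions: EtMgBr (3 equiv), CuI (10 mol %), THF, −30 to 0 °C
Reagents that add atoms: ethylmagnesium bromide 15, CC[Mg]Br
Why: After one equivalent has deprotonated O3–H, the copper-catalysed Grignard opening of the terminal epoxide should proceed by SN2 attack at the unhindered C6, which joins C6–C7 and leaves C5 untouched.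

Step 8
Reactants: 16 (3S,5R)-1-[4-(benzyloxy)-3-methoxyphenyl]octane-3,5-diol; 17 acetic anhydride
Product: 18 (3S,5R)-1-[4-(benzyloxy)-3-methoxyphenyl]octane-3,5-diyl diacetate
Conditions: Ac2O, pyridine, DMAP (cat.), CH2Cl2, 0 °C to rt
Reagents that add atoms: acetic anhydride 17, CC(=O)OC(C)=O
Why: DMAP-catalysed O-acetylation esterifies both secondary alcohols at oxygen and therefore with retention at C3 and C5.

Step 9
Reactants: 18 (3S,5R)-1-[4-(benzyloxy)-3-methoxyphenyl]octane-3,5-diyl diacetate
Product: 19 (3S,5R)-1-(4-hydroxy-3-methoxyphenyl)octane-3,5-diyl diacetate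
Conditions: H2 (1 atm), 10% Pd/C, EtOAc, rt
Reagents that add atoms: none
Why: Catalytic hydrogenolysis cleaves only the benzylic C–O bond of the aryl benzyl ether, and the non-benzylic secondary acetates should survive in the aprotic, non-transesterifying solvent.

Compound list
1 | dihydroconiferyl alcohol, 4-(3-hydroxypropyl)-2-methoxyphenol | COc1cc(CCCO)ccc1O | starting material
2 | benzyl bromide | BrCc1ccccc1 | starting material
3 | 3-[4-(benzyloxy)-3-methoxyphenyl]propan-1-ol | COc1cc(CCCO)ccc1OCc1ccccc1 | intermediate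
4 | 3-[4-(benzyloxy)-3-methoxyphenyl]propanal | COc1cc(CCC=O)ccc1OCc1ccccc1 | intermediate
5 | (+)-B-allyldiisopinocampheylborane, isopinocampheyl groups from (−)-α-pinene | C=CCB([C@H]1C[C@H]2C[C@@H]([C@@H]1C)C2(C)C)[C@H]1C[C@H]2C[C@@H]([C@@H]1C)C2(C)C | starting material
6 | (3S)-1-[4-(benzyloxy)-3-methoxyphenyl]hex-5-en-3-yl diisopinocampheylborinate | C=CC[C@H](CCc1ccc(OCc2ccccc2)c(OC)c1)OB([C@H]1C[C@H]2C[C@@H]([C@@H]1C)C2(C)C)[C@H]1C[C@H]2C[C@@H]([C@@H]1C)C2(C)C | intermediate
7 | (3S)-1-[4-(benzyloxy)-3-methoxyphenyl]hex-5-en-3-ol | C=CC[C@H](CCc1ccc(OCc2ccccc2)c(OC)c1)O | intermediate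
8 | di-tert-butyl dicarbonate | CC(C)(C)OC(=O)OC(=O)OC(C)(C)C | starting material
9 | tert-butyl (3S)-1-[4-(benzyloxy)-3-methoxyphenyl]hex-5-en-3-yl carbonate | C=CC[C@H](CCc1ccc(OCc2ccccc2)c(OC)c1)OC(=O)OC(C)(C)C | intermediate
10 | iodine monobromide | IBr | starting material
11 | (4S,6S)-4-{2-[4-(benzyloxy)-3-methoxyphenyl]ethyl}-2-tert-butoxy-6-(iodomethyl)-1,3-dioxan-2-ylium bromide | CC(C)(C)OC1=[O+][C@@H](CCc2ccc(OCc3ccccc3)c(OC)c2)C[C@@H](CI)O1.[Br-] | intermediate
12 | (4S,6S)-4-{2-[4-(benzyloxy)-3-methoxyphenyl]ethyl}-6-(iodomethyl)-1,3-dioxan-2-one (cis) | O=C1O[C@@H](CCc2ccc(OCc3ccccc3)c(OC)c2)C[C@@H](CI)O1 | intermediate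
13 | (2S,4S)-6-[4-(benzyloxy)-3-methoxyphenyl]-1-iodohexane-2,4-diol | O[C@@H](CCc1ccc(OCc2ccccc2)c(OC)c1)C[C@@H](CI)O | intermediate
14 | (2S)-4-[4-(benzyloxy)-3-methoxyphenyl]-1-[(2S)-oxiran-2-yl]butan-2-ol | O[C@@H](CCc1ccc(OCc2ccccc2)c(OC)c1)C[C@H]1CO1 | intermediate
15 | ethylmagnesium bromide | CC[Mg]Br | starting material
16 | (3S,5R)-1-[4-(benzyloxy)-3-methoxyphenyl]octane-3,5-diol | CCC[C@H](C[C@H](CCc1ccc(OCc2ccccc2)c(OC)c1)O)O | intermediate
17 | acetic anhydride | CC(=O)OC(C)=O | starting material
18 | (3S,5R)-1-[4-(benzyloxy)-3-methoxyphenyl]octane-3,5-diyl diacetate | CCC[C@H](C[C@H](CCc1ccc(OCc2ccccc2)c(OC)c1)OC(C)=O)OC(C)=O | intermediate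
19 | (3S,5R)-1-(4-hydroxy-3-methoxyphenyl)octane-3,5-diyl diacetate | CCC[C@H](C[C@H](CCc1ccc(O)c(OC)c1)OC(C)=O)OC(C)=O | target

Total step count: 9. Longest linear sequence: 9 steps (1 to 19).

Steps most likely to fail

Step 5.
- Risk: electrophilic halogenation of the dialkoxyarene may compete with capture of the iodonium ion, and the preference for the diequatorial chair may be too small for a clean cis closure.
- Fallback: it uses no electrophilic halogen and sets C5 under reagent control. It sets out from 7 and comes back at 19.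
- Alcohol 7 is silylated (TBSCl, imidazole, DMF) to the silyl ether F1.
- A Lemieux–Johnson cleavage (OsO4 cat., NaIO4, 2,6-lutidine, dioxane–H2O) passes through the vicinal diol F2 and removes C6 to give the β-silyloxy aldehyde F3.
- A second Brown allylation with the same borane 5 gives the borinate F4 and, after alkaline peroxide, the syn homoallylic alcohol F5. In F5 the allyl group supplies C6–C8.
- TBAF in THF frees the unsaturated diol F6, and Ac2O/pyridine/DMAP gives the unsaturated diacetate F7.
- H2 over Pd/C saturates C7=C8 and cleaves the benzyl ether in one operation to give 19.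

Step 7.
- Risk: halide from the magnesium and copper salts may open the oxirane faster than ethyl is transferred, and the transfer may become sluggish once O3 is a magnesium alkoxide.
- Fallback: it replaces the organocopper chemistry by a hard sp-carbon nucleophile and postpones saturation to the last step. It sets out from 14 and comes back at 19.
- Lithium acetylide–ethylenediamine complex in DMSO at rt opens 14 at C6 to the alkynyl diol F8.
- Ac2O/pyridine/DMAP gives the alkynyl diacetate F9.
- H2 over Pd/C reduces C7≡C8 fully and removes the benzyl group to give 19.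

Step 3.
- Risk: facial selectivity on an unbranched aldehyde may be insufficient, and the product may be hard to separate from the terpene alcohol.
- Fallback: it takes C3 from a resolution and forms C4–C5 instead of C3–C4. It sets out from 4 and comes back at 7.
- A Corey–Chaykovsky methylenation (Me3SI, NaH, DMSO–THF, 0 °C) converts 4 into the racemic oxirane F10.
- A Jacobsen hydrolytic kinetic resolution follows, with (S,S)-N,N'-bis(3,5-di-tert-butylsalicylidene)cyclohexane-1,2-diaminatocobalt acetate (a complex of trivalent cobalt) and 0.55 equiv of H2O.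
- The resolution should leave the (S)-oxirane F11 and hydrolyse its antipode to the (R)-diol F12, which is removed by chromatography.
- Vinylmagnesium bromide with catalytic CuI in THF at −20 °C opens F11 at C4 and gives 7.

Further compounds
F1 | step 5 | tert-butyl({(3S)-1-[4-(benzyloxy)-3-methoxyphenyl]hex-5-en-3-yl}oxy)dimethylsilane | C=CC[C@H](CCc1ccc(OCc2ccccc2)c(OC)c1)O[Si](C)(C)C(C)(C)C
F2 | step 5 | (4S)-6-[4-(benzyloxy)-3-methoxyphenyl]-4-[(tert-butyldimethylsilyl)oxy]hexane-1,2-diol, both C2 epimers | OCC(O)C[C@H](CCc1ccc(OCc2ccccc2)c(OC)c1)O[Si](C)(C)C(C)(C)C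
F3 | step 5 | (3S)-5-[4-(benzyloxy)-3-methoxyphenyl]-3-[(tert-butyldimethylsilyl)oxy]pentanal | O=CC[C@H](CCc1ccc(OCc2ccccc2)c(OC)c1)O[Si](C)(C)C(C)(C)C
F4 | step 5 | (4R,6S)-8-[4-(benzyloxy)-3-methoxyphenyl]-6-[(tert-butyldimethylsilyl)oxy]oct-1-en-4-yl diisopinocampheylborinate | C=CC[C@H](C[C@H](CCc1ccc(OCc2ccccc2)c(OC)c1)O[Si](C)(C)C(C)(C)C)OB([C@H]1C[C@H]2C[C@@H]([C@@H]1C)C2(C)C)[C@H]1C[C@H]2C[C@@H]([C@@H]1C)C2(C)C
F5 | step 5 | (4R,6S)-8-[4-(benzyloxy)-3-methoxyphenyl]-6-[(tert-butyldimethylsilyl)oxy]oct-1-en-4-ol | C=CC[C@H](C[C@H](CCc1ccc(OCc2ccccc2)c(OC)c1)O[Si](C)(C)C(C)(C)C)O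
F6 | step 5 | (4R,6S)-8-[4-(benzyloxy)-3-methoxyphenyl]oct-1-ene-4,6-diol | C=CC[C@H](C[C@H](CCc1ccc(OCc2ccccc2)c(OC)c1)O)O
F7 | step 5 | (4R,6S)-8-[4-(benzyloxy)-3-methoxyphenyl]oct-1-ene-4,6-diyl diacetate | C=CC[C@H](C[C@H](CCc1ccc(OCc2ccccc2)c(OC)c1)OC(C)=O)OC(C)=O
F8 | step 7 | (3S,5R)-1-[4-(benzyloxy)-3-methoxyphenyl]oct-7-yne-3,5-diol | C#CC[C@H](C[C@H](CCc1ccc(OCc2ccccc2)c(OC)c1)O)O
F9 | step 7 | (3S,5R)-1-[4-(benzyloxy)-3-methoxyphenyl]oct-7-yne-3,5-diyl diacetate | C#CC[C@H](C[C@H](CCc1ccc(OCc2ccccc2)c(OC)c1)OC(C)=O)OC(C)=O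
F10 | step 3 | racemic 2-{2-[4-(benzyloxy)-3-methoxyphenyl]ethyl}oxirane | COc1cc(CCC2CO2)ccc1OCc1ccccc1
F11 | step 3 | (2S)-2-{2-[4-(benzyloxy)-3-methoxyphenyl]ethyl}oxirane | COc1cc(CC[C@H]2CO2)ccc1OCc1ccccc1
F12 | step 3 | (2R)-4-[4-(benzyloxy)-3-methoxyphenyl]butane-1,2-diol | OC[C@H](O)CCc1ccc(OCc2ccccc2)c(OC)c1
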